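Late in a run you want to know what has become of the bis adduct already made, so follow the partner that reaches it.

common to all: substrate 20 mM

| run | partner | time | remark |
|---|---|---|---|
| alder | 18.0 mM (fed, over 6.00 h) | 6.0 h | all but partner at the start; partner goes in evenly over 6.00 h, the run ends at 6.0 h |
| maple | 18.0 mM | 6.0 h | everything together in a closed stirred flask, run for 6.0 h |
| elm | 18.0 mM |  | one stirred flow tank at steady state, fed with the mixture as stated, mean residence time 6.0 h |
| oak | 18.0 mM | 6.0 h | a tube with plug flow, the mixed feed as stated, residence time 6.0 h |

    substrate + partner → single product (k1 = 3.3 M⁻¹ min⁻¹)
    partner + single product → bis adduct (k2 = 0.31 M⁻¹ min⁻¹)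
    partner + bis adduct → tris adduct (k3 = 8.5 M⁻¹ min⁻¹)
    partner ⇌ dormant form (K4 = 1.3, k4 = 0.012 min⁻¹)
    bis adduct ⇌ isomer of the product (K5 = 0.50, k5 = 0.032 min⁻¹)

* the set-up with the highest share of bis adduct in all that became bis adduct or tris adduct or isomer of the product, at the outlet or at the end ("none" if the first two lie within 2 percentage points) (alder / maple / elm / oak / none)
* share of bis adduct in all that became bis adduct or tris adduct or isomer of the product, at the outlet or at the end, alder
* share of bis adduct in all that became bis adduct or tris adduct or isomer of the product, at the outlet or at the end, maple
* share of bis adduct in all that became bis adduct or tris adduct or isomer of the product, at the outlet or at the end, elm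
* share of bis adduct in all that became bis adduct or tris adduct or isomer of the product, at the outlet or at the end, oak

- the stated concentrations are those of everything mixed, before any reaction; amounts are the same in each set-up
- the feed brings no volume worth counting
- run time (alder): 6.0 h

The partner is the limiting reagent, 18.0 mM against 20 mM of substrate. Write its balance and you see that each of the three addition steps carries the partner concentration as a factor, whether the partner is fed or charged at once. Divide by that concentration and the clock becomes partner exposure, the partner concentration summed over time. Two times then remain, both reckoned at the whole charge of partner. One e-fold of substrate takes 16.8 min. Bis adduct and its isomer interconvert with a half-life of 0.361 h by the forward step alone, short against the 6.0 h run, so you can treat them as one pool holding 66.7% as bis adduct. One e-fold of that pool, drained to tris adduct, takes 9.80 min, less than the substrate needs.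

Their ratio is the drain ratio, 1.72: pool e-folds per substrate e-fold at equal exposure. In the stirred tank elm the ratio of the balances comes by hand. Tris adduct leaving per pool leaving equals the drain ratio times substrate converted per substrate left, and the partner level cancels. So the share in elm is the bis part of the pool divided by one plus that product. My reckoning stops here, short of the substrate left in elm, which takes the coupled balances of that tank solved together; I add only that the tube oak runs in time as the closed flask maple does.

The forecast compares the set-ups through partner exposure and adds “Dormant partner acts as a slow reservoir”: alder best, with alder 35%, maple and oak 27% each, elm 17.5%.

The flask puts alder first at 36.1%, with maple and oak at 30.0% and elm at 17.6%. The tank elm holds 7.61 mM of substrate. Put that into the rule with the drain ratio and elm's share comes to 17.6%. Strike the step to tris adduct out of alder and the drain ratio is zero, which leaves the pool's bis part of 66.7%; that alder run gives 69.1%.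

(The constants are those of an exercise; no experiment stands behind them.)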